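## Retrosynthetic overview

1. Last operations: Si–O cleavage at the cyclopropyl carbinol, preceded by a stereoconvergent carboxylate displacement on an α-bromo ethyl ketone that makes the (Z)-coumarate C–O bond and the acyloxy stereocentre together.
2. Dihydropyranone (second ring): acrylate ring-closing metathesis after an anti-selective organocatalytic allylboration of an α-silyloxy aldehyde.
3. Carbinol centre: catalyst-controlled oxazaborolidine reduction of an α-keto acetal that is electronically differentiated from the ethyl ketone.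
4. Cyclopropane (first ring, first two stereocentres): cinchona-amine ammonium-ylide cyclopropanation of ethyl vinyl ketone with 3-bromo-1,1-dimethoxypropan-2-one.
5. Ring order: cyclopropane first, lactone second; every starting material is achiral.

Assumption: catalyst senses are taken as 9-O-methylquinine → (1S,2S) ring and (R)-TRIP → Re-face allylation; each is checked on first use and the mirror-image or pseudoenantiomeric catalyst is used if the sense is opposite. Me-CBS, also checked on first use, is taken as the enantiomer that furnishes the (1S)-carbinol (dimethoxymethyl as the large group).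

## Route

Step 1
Reactants: 1 pent-1-en-3-one; 2 3-bromo-1,1-dimethoxypropan-2-one
Product: 3 2,2-dimethoxy-1-[(1S,2S)-2-propanoylcyclopropyl]ethan-1-one
Conditions: 9-O-methylquinine (20 mol%), Cs2CO3 (1.3 equiv), MeCN, 80 °C, 2 added slowly to excess 1
Reagents that add atoms: none
Why: Cinchona-amine ammonium-ylide cyclopropanation (Michael-initiated ring closure): the quinuclidine nitrogen is alkylated by 2, Cs2CO3 gives the keto-stabilised ylide, this adds to 1 and the enolate closes by 3-exo-tet displacement of the chiral ammonium group, so both ring stereocentres (trans, 1S,2S) are set by the catalyst.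

Step 2
Reactants: 3 2,2-dimethoxy-1-[(1S,2S)-2-propanoylcyclopropyl]ethan-1-one
Product: 4 1-[(1S,2S)-2-[(1S)-1-hydroxy-2,2-dimethoxyethyl]cyclopropyl]propan-1-one
Conditions: Me-CBS [1-methyl-3,3-diphenyltetrahydro-1H,3H-pyrrolo[1,2-c][1,3,2]oxazaborole] (10 mol%, of the appropriate hand for the (S)-carbinol), catecholborane (1.2 equiv), toluene, −78 °C; then MeOH, aqueous work-up
Reagents that add atoms: none
Why: Corey–Bakshi–Shibata reduction: the α,α-dimethoxy ketone is far more electrophilic than the ethyl cyclopropyl ketone and is the only carbonyl reduced at −78 °C, and the oxazaborolidine delivers hydride to its Re face (O > CH(OMe)2 > cyclopropyl) to give the (S)-carbinol under catalyst control, with any minor ring enantiomer becoming a separable diastereomer.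

Step 3
Reactants: 4 1-[(1S,2S)-2-[(1S)-1-hydroxy-2,2-dimethoxyethyl]cyclopropyl]propan-1-one
Product: 7 (2S)-2-[(1S,2S)-2-propanoylcyclopropyl]-2-(triethylsilyloxy)acetaldehyde, via silyl ether acetal 5 (not isolated), via collidinium salt 6 (not isolated)
Conditions: Et3SiOTf (3 equiv), 2,4,6-collidine (4.5 equiv), CH2Cl2, 0 °C; then H2O, 0 °C to rt
Reagents that add atoms: triethylsilyl trifluoromethanesulfonate, CC[Si](CC)(CC)OS(=O)(=O)C(F)(F)F; water, O
Why: One-flask O-silylation and silyl triflate/collidine deacetalisation: the alcohol is silylated first, the dimethyl acetal is then converted into a collidinium salt that water hydrolyses to the aldehyde under non-acidic conditions, so the silyl ether, the ketone and the α-stereocentre are kept.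

Step 4
Reactants: 7 (2S)-2-[(1S,2S)-2-propanoylcyclopropyl]-2-(triethylsilyloxy)acetaldehyde; 8 2-allyl-4,4,5,5-tetramethyl-1,3,2-dioxaborolane
Product: 9 1-[(1S,2S)-2-[(1S,2R)-2-hydroxy-1-(triethylsilyloxy)pent-4-en-1-yl]cyclopropyl]propan-1-one
Conditions: (R)-TRIP [(R)-3,3'-bis(2,4,6-triisopropylphenyl)-1,1'-binaphthyl-2,2'-diyl hydrogen phosphate] (5 mol%), toluene, 4 Å MS, −30 °C
Reagents that add atoms: none
Why: Chiral phosphoric acid-catalysed allylboration through a closed chair transition state: Felkin–Anh attack anti to the silyloxy group and the Re-face preference imposed by (R)-TRIP reinforce each other and set the (2R) carbinol 1,2-anti to the silyl ether, while the ketone does not react at −30 °C.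

Step 5
Reactants: 9 1-[(1S,2S)-2-[(1S,2R)-2-hydroxy-1-(triethylsilyloxy)pent-4-en-1-yl]cyclopropyl]propan-1-one; 10 prop-2-enoyl chloride
Product: 11 (1S,2R)-1-[(1S,2S)-2-propanoylcyclopropyl]-1-(triethylsilyloxy)pent-4-en-2-yl prop-2-enoate
Conditions: iPr2NEt, CH2Cl2, −20 to 0 °C
Reagents that add atoms: none
Why: O-acylation of the only free hydroxyl with an acid chloride (esterification), no stereocentre involved.

Step 6
Reactants: 11 (1S,2R)-1-[(1S,2S)-2-propanoylcyclopropyl]-1-(triethylsilyloxy)pent-4-en-2-yl prop-2-enoate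
Product: 12 (6R)-6-[(S)-[(1S,2S)-2-propanoylcyclopropyl](triethylsilyloxy)methyl]-5,6-dihydro-2H-pyran-2-one
Conditions: second-generation Grubbs catalyst RuCl2(H2IMes)(PCy3)(=CHPh) (5 mol%), CH2Cl2 (5 mM), 40 °C
Reagents that add atoms: none
Why: Ring-closing metathesis of the acrylate with the terminal alkene closes the six-membered α,β-unsaturated lactone, driven by loss of ethene.

Step 7
Reactants: 12 (6R)-6-[(S)-[(1S,2S)-2-propanoylcyclopropyl](triethylsilyloxy)methyl]-5,6-dihydro-2H-pyran-2-one
Product: 14 (6R)-6-[(S)-[(1S,2S)-2-(2-bromopropanoyl)cyclopropyl](triethylsilyloxy)methyl]-5,6-dihydro-2H-pyran-2-one as a mixture of both CHBr epimers, via trimethylsilyl enol ether 13 (not isolated)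
Conditions: Me3SiOTf (1.2 equiv), Et3N (1.5 equiv), CH2Cl2, −20 °C; then N-bromosuccinimide (1.05 equiv), NaHCO3, THF, −78 to −20 °C
Reagents that add atoms: N-bromosuccinimide, O=C1CCC(=O)N1Br
Why: Soft enolisation (only the ethyl CH2 can enolise; the cyclopropyl CH and the lactone are not deprotonated by Et3N) followed by electrophilic bromination of the silyl enol ether gives the α-bromo ketone regioselectively, its C–Br configuration being irrelevant because the next step is stereoconvergent.

Step 8
Reactants: 15 (2E)-3-(4-hydroxyphenyl)prop-2-enoic acid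
Product: 16 (2Z)-3-(4-hydroxyphenyl)prop-2-enoic acid
Conditions: hν (365 nm), MeOH, rt, argon; chromatography and storage in the dark
Reagents that add atoms: none
Why: Direct E to Z photoisomerisation of the cinnamate chromophore to a photostationary mixture, from which the Z acid is separated.

Step 9
Reactants: 14 (6R)-6-[(S)-[(1S,2S)-2-(2-bromopropanoyl)cyclopropyl](triethylsilyloxy)methyl]-5,6-dihydro-2H-pyran-2-one (both epimers); 16 (2Z)-3-(4-hydroxyphenyl)prop-2-enoic acid
Product: 18 (2R)-1-oxo-1-[(1S,2S)-2-[(S)-[(2R)-6-oxo-3,6-dihydro-2H-pyran-2-yl](triethylsilyloxy)methyl]cyclopropyl]propan-2-yl (2Z)-3-(4-hydroxyphenyl)prop-2-enoate, via potassium carboxylate 17 (not isolated)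
Conditions: 16 (1.5 equiv), solid KHCO3 (1.5 equiv), N-(9-anthracenylmethyl)-O-allylcinchonidinium bromide (15 mol%; pseudoenantiomeric cinchoninium salt if the sense is opposite), toluene/CH2Cl2 3:1, 0 °C, dark
Reagents that add atoms: none
Why: Proposed new method: a catalyst-controlled stereoconvergent SN2 acyloxylation in which bromide from the ammonium bromide pool epimerises the CHBr centre of 14 by degenerate exchange faster than the sparingly soluble carboxylate 17 is carried into solution, and the chiral ammonium–carboxylate ion pair displaces bromide with inversion from the (2S) epimer only, so that the ester C–O bond and the (2R) centre form together while the phenol (not deprotonated by hydrogencarbonate) and the Z-alkene are untouched; the closest known reaction type is the enantioconvergent azidation of racemic α-bromo ketones under chiral quaternary-ammonium phase-transfer catalysis, together with the classical carboxylate displacement of α-halo ketones.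

Step 10
Reactants: 18 (2R)-1-oxo-1-[(1S,2S)-2-[(S)-[(2R)-6-oxo-3,6-dihydro-2H-pyran-2-yl](triethylsilyloxy)methyl]cyclopropyl]propan-2-yl (2Z)-3-(4-hydroxyphenyl)prop-2-enoate
Product: 19 (2R)-1-[(1S,2S)-2-[(S)-hydroxy[(2R)-6-oxo-3,6-dihydro-2H-pyran-2-yl]methyl]cyclopropyl]-1-oxopropan-2-yl (2Z)-3-(4-hydroxyphenyl)prop-2-enoate
Conditions: HF·pyridine, pyridine, THF, 0 °C, dark
Reagents that add atoms: none
Why: Fluoride-mediated cleavage of the secondary triethylsilyl ether under buffered mildly acidic conditions, which leave the lactone, the Z-enoate, the phenol and the epimerisable α-acyloxy ketone untouched.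

## Compound list

1 | pent-1-en-3-one | CCC(=O)C=C | starting material
2 | 3-bromo-1,1-dimethoxypropan-2-one | COC(OC)C(=O)CBr | starting material
3 | 2,2-dimethoxy-1-[(1S,2S)-2-propanoylcyclopropyl]ethan-1-one | CCC(=O)[C@H]1C[C@@H]1C(=O)C(OC)OC | intermediate
4 | 1-[(1S,2S)-2-[(1S)-1-hydroxy-2,2-dimethoxyethyl]cyclopropyl]propan-1-one | CCC(=O)[C@H]1C[C@@H]1[C@H](O)C(OC)OC | intermediate
5 | 1-[(1S,2S)-2-[(1S)-2,2-dimethoxy-1-(triethylsilyloxy)ethyl]cyclopropyl]propan-1-one | CCC(=O)[C@H]1C[C@@H]1[C@H](O[Si](CC)(CC)CC)C(OC)OC | intermediate (not isolated)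
6 | 1-[(2S)-1-methoxy-2-[(1S,2S)-2-propanoylcyclopropyl]-2-(triethylsilyloxy)ethyl]-2,4,6-trimethylpyridinium triflate (both C1 epimers) | CCC(=O)[C@H]1C[C@@H]1[C@H](O[Si](CC)(CC)CC)C(OC)[n+]1c(C)cc(C)cc1C.[O-]S(=O)(=O)C(F)(F)F | intermediate (not isolated)
7 | (2S)-2-[(1S,2S)-2-propanoylcyclopropyl]-2-(triethylsilyloxy)acetaldehyde | CCC(=O)[C@H]1C[C@@H]1[C@H](O[Si](CC)(CC)CC)C=O | intermediate
8 | 2-allyl-4,4,5,5-tetramethyl-1,3,2-dioxaborolane | C=CCB1OC(C)(C)C(C)(C)O1 | starting material
9 | 1-[(1S,2S)-2-[(1S,2R)-2-hydroxy-1-(triethylsilyloxy)pent-4-en-1-yl]cyclopropyl]propan-1-one | CCC(=O)[C@H]1C[C@@H]1[C@H](O[Si](CC)(CC)CC)[C@H](O)CC=C | intermediate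
10 | prop-2-enoyl chloride | C=CC(=O)Cl | starting material
11 | (1S,2R)-1-[(1S,2S)-2-propanoylcyclopropyl]-1-(triethylsilyloxy)pent-4-en-2-yl prop-2-enoate | CCC(=O)[C@H]1C[C@@H]1[C@H](O[Si](CC)(CC)CC)[C@H](OC(=O)C=C)CC=C | intermediate
12 | (6R)-6-[(S)-[(1S,2S)-2-propanoylcyclopropyl](triethylsilyloxy)methyl]-5,6-dihydro-2H-pyran-2-one | CCC(=O)[C@H]1C[C@@H]1[C@H](O[Si](CC)(CC)CC)[C@H]1CC=CC(=O)O1 | intermediate
13 | (6R)-6-[(S)-(triethylsilyloxy)[(1S,2S)-2-[(1Z)-1-(trimethylsilyloxy)prop-1-en-1-yl]cyclopropyl]methyl]-5,6-dihydro-2H-pyran-2-one | C/C=C(\O[Si](C)(C)C)[C@H]1C[C@@H]1[C@H](O[Si](CC)(CC)CC)[C@H]1CC=CC(=O)O1 | intermediate (not isolated)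
14 | (6R)-6-[(S)-[(1S,2S)-2-(2-bromopropanoyl)cyclopropyl](triethylsilyloxy)methyl]-5,6-dihydro-2H-pyran-2-one (both CHBr epimers) | CC(Br)C(=O)[C@H]1C[C@@H]1[C@H](O[Si](CC)(CC)CC)[C@H]1CC=CC(=O)O1 | intermediate
15 | (2E)-3-(4-hydroxyphenyl)prop-2-enoic acid | OC(=O)/C=C/c1ccc(O)cc1 | starting material
16 | (2Z)-3-(4-hydroxyphenyl)prop-2-enoic acid | OC(=O)/C=C\c1ccc(O)cc1 | intermediate
17 | potassium (2Z)-3-(4-hydroxyphenyl)prop-2-enoate | [K+].[O-]C(=O)/C=C\c1ccc(O)cc1 | intermediate (not isolated)
18 | (2R)-1-oxo-1-[(1S,2S)-2-[(S)-[(2R)-6-oxo-3,6-dihydro-2H-pyran-2-yl](triethylsilyloxy)methyl]cyclopropyl]propan-2-yl (2Z)-3-(4-hydroxyphenyl)prop-2-enoate | C[C@@H](OC(=O)/C=C\c1ccc(O)cc1)C(=O)[C@H]1C[C@@H]1[C@H](O[Si](CC)(CC)CC)[C@H]1CC=CC(=O)O1 | intermediate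
19 | (2R)-1-[(1S,2S)-2-[(S)-hydroxy[(2R)-6-oxo-3,6-dihydro-2H-pyran-2-yl]methyl]cyclopropyl]-1-oxopropan-2-yl (2Z)-3-(4-hydroxyphenyl)prop-2-enoate | C[C@@H](OC(=O)/C=C\c1ccc(O)cc1)C(=O)[C@H]1C[C@@H]1[C@H](O)[C@H]1CC=CC(=O)O1 | target

## Step count and risks

Total steps: 10. Longest linear sequence: 9 (steps 1 to 7, then 9 and 10; step 8 is a one-step side branch).

**Step 9 (the new acyloxylation).** Epimerisation of the bromide may be slower than substitution, or the ion pair may not discriminate the two epimers well enough. The fallback uses known chemistry and sets out from lactone 12, so the bromination of step 7 is skipped. D-Proline-catalysed α-aminoxylation of the ethyl ketone with nitrosobenzene (DMSO, rt, slow addition) gives (6R)-6-[(S)-[(1S,2S)-2-[(2S)-2-(anilinooxy)propanoyl]cyclopropyl](triethylsilyloxy)methyl]-5,6-dihydro-2H-pyran-2-one F1. Zn in AcOH/THF at 0 °C cleaves the N–O bond to the (2S)-hydroxy ketone (6R)-6-[(S)-[(1S,2S)-2-[(2S)-2-hydroxypropanoyl]cyclopropyl](triethylsilyloxy)methyl]-5,6-dihydro-2H-pyran-2-one F2. Mitsunobu esterification of F2 with acid 16 (PPh3, diisopropyl azodicarboxylate, THF, 0 °C, dark) proceeds with inversion at the carbinol carbon and engages only the carboxylic acid of 16. It comes back to the route at 18.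

**Step 2 (chemoselective, catalyst-controlled reduction of one of two ketones).** The ethyl ketone may be reduced competitively, or the facial control may be weak. The fallback removes the second ketone and sets out from 2. The cyclopropanation of step 1 is run with N-methoxy-N-methylacrylamide in place of 1 to give (1S,2S)-2-(2,2-dimethoxyacetyl)-N-methoxy-N-methylcyclopropane-1-carboxamide F3. The same oxazaborolidine reduction then gives (1S,2S)-2-[(1S)-1-hydroxy-2,2-dimethoxyethyl]-N-methoxy-N-methylcyclopropane-1-carboxamide F4. Et3SiCl/imidazole gives (1S,2S)-2-[(1S)-2,2-dimethoxy-1-(triethylsilyloxy)ethyl]-N-methoxy-N-methylcyclopropane-1-carboxamide F5, and EtMgBr (THF, −20 °C) adds once to the Weinreb amide. It comes back to the route at 5, which is taken on with Et3SiOTf/collidine and water as in step 3.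

**Step 4 (allylboration of a configurationally fragile α-silyloxy aldehyde).** The 1,2-anti selectivity may be insufficient, or 7 may epimerise. The fallback builds the ring by cycloaddition and sets out from 7. Hetero-Diels–Alder reaction with (E)-1-methoxybuta-1,3-diene is catalysed by the tridentate Schiff-base chloride complex of trivalent chromium, CrCl(L), where L is the dianion of the imine from cis-1-aminoindan-2-ol and 3-(1-adamantyl)-2-hydroxy-5-methylbenzaldehyde, using the enantiomer that attacks the Re face of the aldehyde. This gives the cis adduct 1-[(1S,2S)-2-[(S)-[(2R,6S)-6-methoxy-3,6-dihydro-2H-pyran-2-yl](triethylsilyloxy)methyl]cyclopropyl]propan-1-one F6. Pyridinium p-toluenesulfonate in wet acetone gives the lactol 1-[(1S,2S)-2-[(S)-[(2R)-6-hydroxy-3,6-dihydro-2H-pyran-2-yl](triethylsilyloxy)methyl]cyclopropyl]propan-1-one F7, and MnO2 (CH2Cl2, rt) oxidises the allylic lactol. It comes back to the route at 12, so steps 5 and 6 are not needed.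

## Further compounds

F1 | step 9 | (6R)-6-[(S)-[(1S,2S)-2-[(2S)-2-(anilinooxy)propanoyl]cyclopropyl](triethylsilyloxy)methyl]-5,6-dihydro-2H-pyran-2-one | C[C@H](ONc1ccccc1)C(=O)[C@H]1C[C@@H]1[C@H](O[Si](CC)(CC)CC)[C@H]1CC=CC(=O)O1
F2 | step 9 | (6R)-6-[(S)-[(1S,2S)-2-[(2S)-2-hydroxypropanoyl]cyclopropyl](triethylsilyloxy)methyl]-5,6-dihydro-2H-pyran-2-one | C[C@H](O)C(=O)[C@H]1C[C@@H]1[C@H](O[Si](CC)(CC)CC)[C@H]1CC=CC(=O)O1
F3 | step 2 | (1S,2S)-2-(2,2-dimethoxyacetyl)-N-methoxy-N-methylcyclopropane-1-carboxamide | CON(C)C(=O)[C@H]1C[C@@H]1C(=O)C(OC)OC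
F4 | step 2 | (1S,2S)-2-[(1S)-1-hydroxy-2,2-dimethoxyethyl]-N-methoxy-N-methylcyclopropane-1-carboxamide | CON(C)C(=O)[C@H]1C[C@@H]1[C@H](O)C(OC)OC
F5 | step 2 | (1S,2S)-2-[(1S)-2,2-dimethoxy-1-(triethylsilyloxy)ethyl]-N-methoxy-N-methylcyclopropane-1-carboxamide | CON(C)C(=O)[C@H]1C[C@@H]1[C@H](O[Si](CC)(CC)CC)C(OC)OC
F6 | step 4 | 1-[(1S,2S)-2-[(S)-[(2R,6S)-6-methoxy-3,6-dihydro-2H-pyran-2-yl](triethylsilyloxy)methyl]cyclopropyl]propan-1-one | CCC(=O)[C@H]1C[C@@H]1[C@H](O[Si](CC)(CC)CC)[C@H]1CC=C[C@@H](OC)O1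
F7 | step 4 | 1-[(1S,2S)-2-[(S)-[(2R)-6-hydroxy-3,6-dihydro-2H-pyran-2-yl](triethylsilyloxy)methyl]cyclopropyl]propan-1-one (both anomers) | CCC(=O)[C@H]1C[C@@H]1[C@H](O[Si](CC)(CC)CC)[C@H]1CC=CC(O)O1
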